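**Retrosynthetic overview**
1. C5–C6 is the last bond: an intramolecular Nozaki–Hiyama–Kishi addition of the vinylchromium from a (Z)-β-iodoacrylate to the C6 aldehyde. The acrylate β-carbon, normally an acceptor, acts as a donor (β-acylvinyl anion). The alkoxide then lactonises, so the ten-membered carbocycle, C6 and the 15,6-butenolide form in one step.
2. C3–C4: catalytic asymmetric iodo-aldol (β-iodo Morita–Baylis–Hillman) reaction of the C3 aldehyde with methyl propiolate and Me3SiI, then isobutyrylation.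
3. C6–C7 and C13: the 1,3-dioxolan-2-yl radical (a masked formyl anion) adds to a butenolide trans to the C8 side chain, followed by α-methylenation.
4. C7–C8: zinc–ProPhenol addition of methyl propiolate to an enal sets C8; Lindlar reduction and lactonisation give the 12,8-lactone, the first ring.
5. C1–C10 and the C9=C10 geometry: trans-hydroalumination/iodination of mono-silylated 2-butyne-1,4-diol and B-alkyl Suzuki coupling. Ring order: γ-lactone (step 5), then carbocycle and butenolide together (step 12).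

Assumption: the two silyl ether starting materials are bought (catalogue compounds, otherwise one silylation each from 2-butyne-1,4-diol and allyl alcohol); in steps 4 and 9 the catalyst antipode that gives the stated configuration is used (the facial sense is not asserted from memory); atom labels C1–C15 follow germacrane numbering (C3 carries the ester, C6/C7/C8 the lactone carbons, C14 the CH2OH carbon, C12 and C15 the lactone carbonyls).

**Step 1**
Reactants: 1 4-[(tert-butyldimethylsilyl)oxy]but-2-yn-1-ol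
Product: 3 (Z)-4-[(tert-butyldimethylsilyl)oxy]-3-iodobut-2-en-1-ol, via cyclic vinylalanate 2 (not isolated)
Conditions: NaAlH2(OCH2CH2OMe)2 (1.5 equiv), THF, 0 °C; then N-iodosuccinimide, −78 °C to 0 °C
Reagents that add atoms: N-iodosuccinimide, O=C1CCC(=O)N1I; sodium bis(2-methoxyethoxy)aluminium dihydride, [Na+].COCCO[AlH2-]OCCOC (aluminium stays in 2 only)
Why: Hydroxyl-directed trans-hydroalumination of the propargylic alcohol puts aluminium on the distal alkyne carbon (five-membered alanate 2) and iodinolysis with retention gives the Z-iodoalkene that later fixes the C9=C10 geometry; no stereocentre is formed.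

**Step 2**
Reactants: 3 (Z)-4-[(tert-butyldimethylsilyl)oxy]-3-iodobut-2-en-1-ol; 4 (allyloxy)triethylsilane
Product: 6 (E)-3-{[(tert-butyldimethylsilyl)oxy]methyl}-6-[(triethylsilyl)oxy]hex-2-en-1-ol, via alkylborane 5 (not isolated)
Conditions: 4, 9-BBN-H, THF, 0 °C to rt; then 3, Pd(dppf)Cl2 (5 mol%), AsPh3, Cs2CO3, DMF/H2O, rt
Reagents that add atoms: 9-borabicyclo[3.3.1]nonane, B1C2CCCC1CCC2 (boron stays in 5 only)
Why: Anti-Markovnikov hydroboration of 4 and B-alkyl Suzuki–Miyaura coupling with retention at the alkenyl iodide put the propyl chain cis to the CH2OH carbon (future C8); the free alcohol and both silyl ethers tolerate the mild aqueous base.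

**Step 3**
Reactants: 6 (E)-3-{[(tert-butyldimethylsilyl)oxy]methyl}-6-[(triethylsilyl)oxy]hex-2-en-1-ol
Product: 7 (E)-3-{[(tert-butyldimethylsilyl)oxy]methyl}-6-[(triethylsilyl)oxy]hex-2-enal
Conditions: MnO2 (15 equiv), CH2Cl2, rt
Reagents that add atoms: none
Why: Chemoselective allylic oxidation with MnO2 under neutral conditions gives the enal without E/Z isomerisation or loss of the silyl ethers.

**Step 4**
Reactants: 7 (E)-3-{[(tert-butyldimethylsilyl)oxy]methyl}-6-[(triethylsilyl)oxy]hex-2-enal; 8 methyl propiolate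
Product: 9 methyl (4R,5E)-6-{[(tert-butyldimethylsilyl)oxy]methyl}-4-hydroxy-9-[(triethylsilyl)oxy]non-5-en-2-ynoate
Conditions: ProPhenol (antipode giving 4R, 20 mol%), ZnMe2 (3 equiv), Ph3PO (40 mol%), toluene, 4 °C
Reagents that add atoms: none
Why: Catalytic asymmetric alkynylation, in which the zinc acetylide of methyl propiolate (a β-acyl carbanion equivalent) adds 1,2 to the enal inside the chiral dinuclear zinc–ProPhenol complex and this sets C8 (4R in 9).

**Step 5**
Reactants: 9 methyl (4R,5E)-6-{[(tert-butyldimethylsilyl)oxy]methyl}-4-hydroxy-9-[(triethylsilyl)oxy]non-5-en-2-ynoate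
Product: 11 (5S)-5-[(1E)-2-{[(tert-butyldimethylsilyl)oxy]methyl}-5-[(triethylsilyl)oxy]pent-1-en-1-yl]furan-2(5H)-one, via hydroxy dienoate 10 (not isolated)
Conditions: H2 (1 atm), Pd/CaCO3 poisoned with Pb(OAc)2, quinoline, EtOAc, rt; then PPTS (cat.), CH2Cl2, rt
Reagents that add atoms: none
Why: Lindlar cis-semihydrogenation of the ynoate gives the Z-γ-hydroxy enoate 10, which lactonises to the butenolide; C8 keeps its configuration (the descriptor becomes S only through the priority rules) and the trisubstituted alkene is not reduced.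

**Step 6**
Reactants: 11 (5S)-5-[(1E)-2-{[(tert-butyldimethylsilyl)oxy]methyl}-5-[(triethylsilyl)oxy]pent-1-en-1-yl]furan-2(5H)-one; 12 1,3-dioxolane
Product: 13 (4S,5R)-5-[(1E)-2-{[(tert-butyldimethylsilyl)oxy]methyl}-5-[(triethylsilyl)oxy]pent-1-en-1-yl]-4-(1,3-dioxolan-2-yl)oxolan-2-one
Conditions: benzophenone (20 mol%), 12 as solvent (degassed), hν (350–365 nm), rt
Reagents that add atoms: none
Why: Photosensitised hydrogen abstraction from the solvent gives the nucleophilic 1,3-dioxolan-2-yl radical (a masked formyl anion), which adds to the butenolide β-carbon anti to the C8 alkenyl group (Giese-type radical conjugate addition) and so sets C7 trans to C8 under neutral conditions that do not touch the acidic C8–H.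

**Step 7**
Reactants: 13 (4S,5R)-5-[(1E)-2-{[(tert-butyldimethylsilyl)oxy]methyl}-5-[(triethylsilyl)oxy]pent-1-en-1-yl]-4-(1,3-dioxolan-2-yl)oxolan-2-one; 14 N,N-dimethylmethyleneiminium iodide (Eschenmoser's salt)
Product: 17 (4S,5R)-5-[(1E)-2-{[(tert-butyldimethylsilyl)oxy]methyl}-5-[(triethylsilyl)oxy]pent-1-en-1-yl]-4-(1,3-dioxolan-2-yl)-3-methylideneoxolan-2-one, via Mannich base 15 (not isolated), via ammonium iodide 16 (not isolated)
Conditions: LiN(iPr)2 (1.1 equiv), THF, −78 °C; 14, −78 °C to rt; then MeI, MeOH, rt; then aq. NaHCO3, CH2Cl2, rt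
Reagents that add atoms: iodomethane, CI (methyl stays in 16 only)
Why: α-Methylenation by enolate Mannich reaction with Eschenmoser's salt, N-methylation and Hofmann-type elimination with NaHCO3; the Mannich group enters trans to C7 but C11 becomes sp2, so only C7 and C8 remain stereogenic.

**Step 8**
Reactants: 17 (4S,5R)-5-[(1E)-2-{[(tert-butyldimethylsilyl)oxy]methyl}-5-[(triethylsilyl)oxy]pent-1-en-1-yl]-4-(1,3-dioxolan-2-yl)-3-methylideneoxolan-2-one
Product: 18 (4E)-4-{[(tert-butyldimethylsilyl)oxy]methyl}-5-[(2R,3S)-3-(1,3-dioxolan-2-yl)-4-methylidene-5-oxooxolan-2-yl]pent-4-enal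
Conditions: (COCl)2 (4 equiv), DMSO (8 equiv), CH2Cl2, −78 to −40 °C; then Et3N, −78 to 0 °C
Reagents that add atoms: none
Why: Swern conditions cleave and oxidise a primary triethylsilyl ether directly to the aldehyde, while the tert-butyldimethylsilyl ether, the dioxolane and the methylene lactone are inert at low temperature.

**Step 9**
Reactants: 18 (4E)-4-{[(tert-butyldimethylsilyl)oxy]methyl}-5-[(2R,3S)-3-(1,3-dioxolan-2-yl)-4-methylidene-5-oxooxolan-2-yl]pent-4-enal; 8 methyl propiolate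
Product: 20 methyl (2Z,3S,6E)-6-{[(tert-butyldimethylsilyl)oxy]methyl}-7-[(2R,3S)-3-(1,3-dioxolan-2-yl)-4-methylidene-5-oxooxolan-2-yl]-3-hydroxy-2-(iodomethylidene)hept-6-enoate, via trimethylsilyl ether 19 (not isolated)
Conditions: 8 (1.5 equiv), Me3SiI (1.3 equiv), B-(o-tolyl) diphenylprolinol-derived oxazaborolidinium triflimide (antipode giving 3S, 20 mol%), EtCN, −78 °C; then 1 M HCl, THF, 0 °C
Reagents that add atoms: iodotrimethylsilane, C[Si](C)(C)I (iodine stays in 19 and 20; silicon in 19 only)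
Why: Asymmetric three-component iodo-aldol (β-iodo Morita–Baylis–Hillman) reaction, in which Me3SiI adds to 8 to give a β-iodo allenolate that attacks the aldehyde bound to the chiral oxazaborolidinium Lewis acid; anti addition gives the Z-iodoacrylate and the catalyst sets C3 (S) independently of the remote lactone stereocentres.

**Step 10**
Reactants: 20 methyl (2Z,3S,6E)-6-{[(tert-butyldimethylsilyl)oxy]methyl}-7-[(2R,3S)-3-(1,3-dioxolan-2-yl)-4-methylidene-5-oxooxolan-2-yl]-3-hydroxy-2-(iodomethylidene)hept-6-enoate; 21 2-methylpropanoyl chloride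
Product: 22 methyl (2Z,3S,6E)-6-{[(tert-butyldimethylsilyl)oxy]methyl}-7-[(2R,3S)-3-(1,3-dioxolan-2-yl)-4-methylidene-5-oxooxolan-2-yl]-2-(iodomethylidene)-3-[(2-methylpropanoyl)oxy]hept-6-enoate
Conditions: 21 (1.5 equiv), pyridine, CH2Cl2, 0 °C
Reagents that add atoms: none
Why: Esterification of the secondary allylic alcohol with the acid chloride; pyridine without DMAP avoids SN2′ attack on the Morita–Baylis–Hillman-type ester and leaves the iodoacrylate and methylene lactone intact.

**Step 11**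
Reactants: 22 methyl (2Z,3S,6E)-6-{[(tert-butyldimethylsilyl)oxy]methyl}-7-[(2R,3S)-3-(1,3-dioxolan-2-yl)-4-methylidene-5-oxooxolan-2-yl]-2-(iodomethylidene)-3-[(2-methylpropanoyl)oxy]hept-6-enoate
Product: 23 methyl (2Z,3S,6E)-7-[(2R,3S)-3-formyl-4-methylidene-5-oxooxolan-2-yl]-6-(hydroxymethyl)-2-(iodomethylidene)-3-[(2-methylpropanoyl)oxy]hept-6-enoate
Conditions: 2 M HCl/THF (1:2), 0 °C to rt; cold NaHCO3 wash; used at once without chromatography
Reagents that add atoms: water, O
Why: Acid-catalysed acetal hydrolysis and desilylation in one operation expose the C6 aldehyde and the C14 alcohol; the esters and the vinyl iodide are stable to dilute aqueous acid, and the β,γ-unsaturated aldehyde is used crude so that C7 is not epimerised and the methylene is not conjugated.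

**Step 12**
Reactants: 23 methyl (2Z,3S,6E)-7-[(2R,3S)-3-formyl-4-methylidene-5-oxooxolan-2-yl]-6-(hydroxymethyl)-2-(iodomethylidene)-3-[(2-methylpropanoyl)oxy]hept-6-enoate
Product: 25 (3S,6R,7S,8R)-14-hydroxy-3-[(2-methylpropanoyl)oxy]germacra-4,9,11(13)-triene-12,8:15,6-diolide (ring path trans at C4=C5 and cis at C9=C10), via hydroxy ester 24 (not isolated)
Conditions: CrCl2 (10 equiv), NiCl2 (0.1 equiv), degassed DMSO, syringe-pump addition to 2 mM, rt; aqueous sodium serinate work-up
Reagents that add atoms: none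
Why: Intramolecular Nozaki–Hiyama–Kishi reaction, in which zerovalent nickel inserts into the C–I bond and transmetalation to trivalent chromium gives a β-acylvinyl chromium (acrylate β-carbon as donor) that adds to the C6 aldehyde anti to the C7–C11 bond with ring carbon C8 inside (Felkin–Anh), predicted to set C6 (R); the Z-γ-alkoxy ester then lactonises to the butenolide, and the free hydroxyl, the esters and the methylene lactone are tolerated.

**Compound list**
1 | 4-[(tert-butyldimethylsilyl)oxy]but-2-yn-1-ol | OCC#CCO[Si](C)(C)C(C)(C)C | starting material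
2 | sodium cyclic vinylalanate (five-membered Al–O–CH2–CH=C ring, two 2-methoxyethoxy groups on Al, CH2OSi on the Al-bearing carbon) | [Na+].COCCO[Al-]1(OCCOC)OC/C=C1/CO[Si](C)(C)C(C)(C)C | intermediate
3 | (Z)-4-[(tert-butyldimethylsilyl)oxy]-3-iodobut-2-en-1-ol | OC/C=C(/CO[Si](C)(C)C(C)(C)C)I | intermediate
4 | (allyloxy)triethylsilane | C=CCO[Si](CC)(CC)CC | starting material
5 | 9-{3-[(triethylsilyl)oxy]propyl}-9-borabicyclo[3.3.1]nonane | CC[Si](CC)(CC)OCCCB1C2CCCC1CCC2 | intermediate
6 | (E)-3-{[(tert-butyldimethylsilyl)oxy]methyl}-6-[(triethylsilyl)oxy]hex-2-en-1-ol | OC/C=C(/CO[Si](C)(C)C(C)(C)C)CCCO[Si](CC)(CC)CC | intermediate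
7 | (E)-3-{[(tert-butyldimethylsilyl)oxy]methyl}-6-[(triethylsilyl)oxy]hex-2-enal | O=C/C=C(/CO[Si](C)(C)C(C)(C)C)CCCO[Si](CC)(CC)CC | intermediate
8 | methyl propiolate | C#CC(=O)OC | starting material
9 | methyl (4R,5E)-6-{[(tert-butyldimethylsilyl)oxy]methyl}-4-hydroxy-9-[(triethylsilyl)oxy]non-5-en-2-ynoate | COC(=O)C#C[C@H](O)/C=C(/CO[Si](C)(C)C(C)(C)C)CCCO[Si](CC)(CC)CC | intermediate
10 | methyl (2Z,4S,5E)-6-{[(tert-butyldimethylsilyl)oxy]methyl}-4-hydroxy-9-[(triethylsilyl)oxy]nona-2,5-dienoate | COC(=O)/C=C\[C@H](O)/C=C(/CO[Si](C)(C)C(C)(C)C)CCCO[Si](CC)(CC)CC | intermediate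
11 | (5S)-5-[(1E)-2-{[(tert-butyldimethylsilyl)oxy]methyl}-5-[(triethylsilyl)oxy]pent-1-en-1-yl]furan-2(5H)-one | O=C1C=C[C@H](O1)/C=C(/CO[Si](C)(C)C(C)(C)C)CCCO[Si](CC)(CC)CC | intermediate
12 | 1,3-dioxolane | C1COCO1 | starting material
13 | (4S,5R)-5-[(1E)-2-{[(tert-butyldimethylsilyl)oxy]methyl}-5-[(triethylsilyl)oxy]pent-1-en-1-yl]-4-(1,3-dioxolan-2-yl)oxolan-2-one | O=C1C[C@H](C2OCCO2)[C@H](O1)/C=C(/CO[Si](C)(C)C(C)(C)C)CCCO[Si](CC)(CC)CC | intermediate
14 | N,N-dimethylmethyleneiminium iodide (Eschenmoser's salt) | C=[N+](C)C.[I-] | starting material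
15 | (3R,4S,5R)-3-[(dimethylamino)methyl] derivative of 13 (Mannich base, 3,4-trans) | O=C1[C@@H](CN(C)C)[C@H](C2OCCO2)[C@H](O1)/C=C(/CO[Si](C)(C)C(C)(C)C)CCCO[Si](CC)(CC)CC | intermediate
16 | trimethylammonium iodide of 15 | O=C1[C@@H](C[N+](C)(C)C)[C@H](C2OCCO2)[C@H](O1)/C=C(/CO[Si](C)(C)C(C)(C)C)CCCO[Si](CC)(CC)CC.[I-] | intermediate
17 | (4S,5R)-5-[(1E)-2-{[(tert-butyldimethylsilyl)oxy]methyl}-5-[(triethylsilyl)oxy]pent-1-en-1-yl]-4-(1,3-dioxolan-2-yl)-3-methylideneoxolan-2-one | O=C1C(=C)[C@H](C2OCCO2)[C@H](O1)/C=C(/CO[Si](C)(C)C(C)(C)C)CCCO[Si](CC)(CC)CC | intermediate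
18 | (4E)-4-{[(tert-butyldimethylsilyl)oxy]methyl}-5-[(2R,3S)-3-(1,3-dioxolan-2-yl)-4-methylidene-5-oxooxolan-2-yl]pent-4-enal | O=C1C(=C)[C@H](C2OCCO2)[C@H](O1)/C=C(/CO[Si](C)(C)C(C)(C)C)CCC=O | intermediate
19 | O-trimethylsilyl ether of 20 | O=C1C(=C)[C@H](C2OCCO2)[C@H](O1)/C=C(/CO[Si](C)(C)C(C)(C)C)CC[C@H](O[Si](C)(C)C)/C(C(=O)OC)=C/I | intermediate
20 | methyl (2Z,3S,6E)-6-{[(tert-butyldimethylsilyl)oxy]methyl}-7-[(2R,3S)-3-(1,3-dioxolan-2-yl)-4-methylidene-5-oxooxolan-2-yl]-3-hydroxy-2-(iodomethylidene)hept-6-enoate | O=C1C(=C)[C@H](C2OCCO2)[C@H](O1)/C=C(/CO[Si](C)(C)C(C)(C)C)CC[C@H](O)/C(C(=O)OC)=C/I | intermediate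
21 | 2-methylpropanoyl chloride | CC(C)C(=O)Cl | starting material
22 | methyl (2Z,3S,6E)-6-{[(tert-butyldimethylsilyl)oxy]methyl}-7-[(2R,3S)-3-(1,3-dioxolan-2-yl)-4-methylidene-5-oxooxolan-2-yl]-2-(iodomethylidene)-3-[(2-methylpropanoyl)oxy]hept-6-enoate | O=C1C(=C)[C@H](C2OCCO2)[C@H](O1)/C=C(/CO[Si](C)(C)C(C)(C)C)CC[C@H](OC(=O)C(C)C)/C(C(=O)OC)=C/I | intermediate
23 | methyl (2Z,3S,6E)-7-[(2R,3S)-3-formyl-4-methylidene-5-oxooxolan-2-yl]-6-(hydroxymethyl)-2-(iodomethylidene)-3-[(2-methylpropanoyl)oxy]hept-6-enoate | O=C1C(=C)[C@H](C=O)[C@H](O1)/C=C(/CO)CC[C@H](OC(=O)C(C)C)/C(C(=O)OC)=C/I | intermediate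
24 | ten-membered hydroxy ester (3S,6R,7R,8R): 25 with the 15,6-lactone open as C6–OH and C15 methyl ester (chromium alkoxide before work-up) | C=C1C(=O)O[C@@H]2/C=C(/CO)CC[C@H](OC(=O)C(C)C)/C(C(=O)OC)=C/[C@@H](O)[C@@H]12 | intermediate
25 | (3S,6R,7S,8R)-14-hydroxy-3-[(2-methylpropanoyl)oxy]germacra-4,9,11(13)-triene-12,8:15,6-diolide, CNP0322767.4 | C=C1C(=O)O[C@@H]2/C=C(/CO)CC[C@H](OC(=O)C(C)C)C3=C[C@@H](OC3=O)[C@@H]12 | target

**Totals and risks**
Total step count: 12. Longest linear sequence: 12 steps (from 1).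

Step 12 (key macrocyclisation) is the most likely to fail, through slow ring closure or the wrong configuration at C6. The fallback closes the ring at C3–C4 instead and makes the polarity-reversed C5–C6 bond intermolecularly, where excess reagent keeps the lifetime of the aldehyde short. It sets out from 17 and comes back at 25. The dioxolane of 17 is cleaved selectively (Et3SiOTf, 2,4,6-collidine, CH2Cl2, 0 °C; then H2O) to lactone aldehyde F1. Coupling with methyl (Z)-3-iodoacrylate (CrCl2, cat. NiCl2, DMF) gives hydroxy ester F2 (not isolated), which lactonises to bis-lactone F3, with C6 set by Felkin–Anh addition and epimers separable here. Iodination (I2, pyridine, CH2Cl2) gives α-iodobutenolide F4, and Swern oxidation of the triethylsilyl ether gives aldehyde F5. Intramolecular CrCl2/NiCl2 addition of the α-iodobutenolide to the C3 aldehyde closes the ring to allylic alcohol F6. Either C3 epimer is usable: the 3S alcohol is acylated with 21, and the 3R alcohol is esterified with isobutyric acid under Mitsunobu inversion, giving silyl ether F7. HF·pyridine in THF then gives 25.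

Step 11 may fail because aldehyde 23 is a β,γ-unsaturated, β-acyloxy aldehyde that can conjugate, epimerise at C7 or eliminate in aqueous acid. The fallback separates the two deprotections and removes the silyl group only after the ring is closed. It sets out from 22 and comes back at 25. Neutral transacetalisation (I2 5 mol%, acetone, rt) gives silyl-protected aldehyde F8. This is cyclised under the conditions of step 12 through hydroxy ester F9 (not isolated) to silyl ether F7, the compound already met in the first fallback. HF·pyridine then gives 25.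

Step 9 may fail through poor catalyst control at C3 in this polyfunctional substrate, or through attack of Me3SiI on the dioxolane or the methylene lactone. The fallback sets C3 by reduction instead of during the C–C bond formation. It sets out from 18 and comes back at 20. The uncatalysed iodo-aldol reaction of 18 with 8 and MgI2 (CH2Cl2, 0 °C) gives epimeric alcohols F10. Dess–Martin periodinane oxidises them to ketone F11. Corey–Bakshi–Shibata reduction (oxazaborolidine antipode giving 3S, catecholborane, toluene, −78 °C) returns 20.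

**Further compounds**
F1 | step 12 | (2R,3S)-2-[(1E)-2-{[(tert-butyldimethylsilyl)oxy]methyl}-5-[(triethylsilyl)oxy]pent-1-en-1-yl]-4-methylidene-5-oxooxolane-3-carbaldehyde | O=C1C(=C)[C@H](C=O)[C@H](O1)/C=C(/CO[Si](C)(C)C(C)(C)C)CCCO[Si](CC)(CC)CC
F2 | step 12 | Z-γ-hydroxy enoate from F1: the CHO carbon becomes (R)-CH(OH)–CH=CH–CO2Me | O=C1C(=C)[C@H]([C@H](O)/C=C\C(=O)OC)[C@H](O1)/C=C(/CO[Si](C)(C)C(C)(C)C)CCCO[Si](CC)(CC)CC
F3 | step 12 | bis-lactone: 17 with the dioxolanyl group replaced by (2R)-5-oxo-2,5-dihydrofuran-2-yl | O=C1C(=C)[C@H]([C@@H]2OC(=O)C=C2)[C@H](O1)/C=C(/CO[Si](C)(C)C(C)(C)C)CCCO[Si](CC)(CC)CC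
F4 | step 12 | α-iodobutenolide: F3 with iodine on the butenolide α-carbon (C4) | O=C1C(=C)[C@H]([C@@H]2OC(=O)C(I)=C2)[C@H](O1)/C=C(/CO[Si](C)(C)C(C)(C)C)CCCO[Si](CC)(CC)CC
F5 | step 12 | aldehyde: F4 with the CH2OSiEt3 terminus (C3) oxidised to CHO | O=C1C(=C)[C@H]([C@@H]2OC(=O)C(I)=C2)[C@H](O1)/C=C(/CO[Si](C)(C)C(C)(C)C)CCC=O
F6 | step 12 | macrocyclic allylic alcohol: 14-O-tert-butyldimethylsilyl ether of 25 without the isobutyryl group (3S epimer shown) | C=C1C(=O)O[C@@H]2/C=C(/CO[Si](C)(C)C(C)(C)C)CC[C@H](O)C3=C[C@@H](OC3=O)[C@@H]12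
F7 | step 12 | 14-O-tert-butyldimethylsilyl ether of 25 | C=C1C(=O)O[C@@H]2/C=C(/CO[Si](C)(C)C(C)(C)C)CC[C@H](OC(=O)C(C)C)C3=C[C@@H](OC3=O)[C@@H]12
F8 | step 11 | 22 with the dioxolane converted to the C6 aldehyde and the silyl ether kept | O=C1C(=C)[C@H](C=O)[C@H](O1)/C=C(/CO[Si](C)(C)C(C)(C)C)CC[C@H](OC(=O)C(C)C)/C(C(=O)OC)=C/I
F9 | step 11 | 14-O-tert-butyldimethylsilyl ether of 24 | C=C1C(=O)O[C@@H]2/C=C(/CO[Si](C)(C)C(C)(C)C)CC[C@H](OC(=O)C(C)C)/C(C(=O)OC)=C/[C@@H](O)[C@@H]12
F10 | step 9 | 20 as the mixture of C3 epimers | O=C1C(=C)[C@H](C2OCCO2)[C@H](O1)/C=C(/CO[Si](C)(C)C(C)(C)C)CCC(O)/C(C(=O)OC)=C/I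
F11 | step 9 | C3 ketone of 20: methyl (2Z,6E)-2-(iodomethylidene)-3-oxo ester | O=C1C(=C)[C@H](C2OCCO2)[C@H](O1)/C=C(/CO[Si](C)(C)C(C)(C)C)CCC(=O)/C(C(=O)OC)=C/I
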